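**Plan**

- Retrosynthesis: the two methoxymethyl ethers are removed and the C4 ketone is taken back to a carbinol; ring C is then cut at O1–C8a, the chain at C2–C3 (aldol), ring A at its C8–prenyl bond, and ring B at its formyl C–C bond and its dimethylpyran ring.
- Enabling feature: O1 is the aryl alkyl ether oxygen joining C8a of ring A to the stereogenic C2, so ring C can be closed by making the C8a–O bond from a C8a bromide while no bond at C2 is touched.
- Forward order: the dimethylpyran ring on ring B is built from resorcinol; ring A is prenylated between bromine and oxygen by directed metalation; the halves are joined at C2–C3; ring C closes in step 12.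
- Stereochemistry: C2 (S) is set by transfer hydrogenation of the 1,3-diketone under RuCl[(S,S)-TsDPEN](p-cymene) control, which also sets a temporary (S) centre at C4. C2 is carried through the C–O coupling with retention, and C4 is erased by oxidation.

Key step: step 12

Assumption: 1-(2-bromo-4-hydroxyphenyl)ethanone (the para-acetylated form of 3-bromophenol), resorcinol, 3-methylbut-2-enoic acid and 1-bromo-3-methylbut-2-ene are taken as purchased compounds.

**Route**

Step 1
Reactants: 1 1-(2-bromo-4-hydroxyphenyl)ethanone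
Product: 2 3-bromo-4-(2-methyl-1,3-dioxolan-2-yl)phenol
Conditions: HOCH2CH2OH, p-TsOH·H2O (cat.), toluene, reflux, Dean–Stark
Reagents that add atoms: ethane-1,2-diol, OCCO
Why: Acid-catalysed ketalisation driven by azeotropic removal of water masks the enolisable acetyl group so that the ring can later be metalated.

Step 2
Reactants: 2 3-bromo-4-(2-methyl-1,3-dioxolan-2-yl)phenol
Product: 3 2-[2-bromo-4-(methoxymethoxy)phenyl]-2-methyl-1,3-dioxolane
Conditions: NaH, DMF, 0 °C; MOMCl, 0 °C → rt
Reagents that add atoms: chloromethyl methyl ether, COCCl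
Why: Williamson-type O-alkylation of the sodium phenoxide installs the methoxymethyl ether, which is base-stable and serves as the ortho-directing group in the next step.

Step 3
Reactants: 3 2-[2-bromo-4-(methoxymethoxy)phenyl]-2-methyl-1,3-dioxolane; 4 1-bromo-3-methylbut-2-ene
Product: 7 2-[2-bromo-4-(methoxymethoxy)-3-(3-methylbut-2-en-1-yl)phenyl]-2-methyl-1,3-dioxolane, via aryllithium 5 (not isolated), via arylcopper 6 (not isolated)
Conditions: LiN(iPr)2, THF, −78 °C; CuBr·SMe2 (1.0 equiv), −78 °C; 4, −78 → 0 °C
Reagents that add atoms: none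
Why: Directed ortho-metalation removes the ring proton between bromine and the coordinating methoxymethoxy group (the most acidic site), the 2-bromoaryllithium is kept at −78 °C so that LiBr is not lost, and after transmetalation the arylcopper substitutes prenyl bromide at its primary carbon (SN2-type allylic substitution).

Step 4
Reactants: 7 2-[2-bromo-4-(methoxymethoxy)-3-(3-methylbut-2-en-1-yl)phenyl]-2-methyl-1,3-dioxolane
Product: 8 1-[2-bromo-4-(methoxymethoxy)-3-(3-methylbut-2-en-1-yl)phenyl]ethanone
Conditions: PPTS (0.2 equiv), THF/H2O (4:1), 45 °C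
Reagents that add atoms: water, O
Why: Mild acid-catalysed ketal hydrolysis of the electron-rich aryl dioxolane should be much faster than cleavage of the aryl methoxymethyl ether, so only the methyl ketone is unmasked.

Step 5
Reactants: 9 resorcinol; 10 3-methylbut-2-enoic acid
Product: 11 7-hydroxy-2,2-dimethylchroman-4-one
Conditions: P2O5/MeSO3H (1:10 w/w), 70 °C
Reagents that add atoms: none
Why: Friedel–Crafts acylation of resorcinol at C4 by the activated acid, followed in the same pot by oxa-Michael addition of the neighbouring hydroxyl to the enone, is the standard one-step chromanone annulation and places the free hydroxyl at C7.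

Step 6
Reactants: 11 7-hydroxy-2,2-dimethylchroman-4-one
Product: 13 2,2-dimethyl-2H-chromen-7-ol, via chromane-4,7-diol 12 (not isolated)
Conditions: NaBH4, MeOH, 0 °C → rt; then p-TsOH·H2O (5 mol %), toluene, 80 °C
Reagents that add atoms: none
Why: Borohydride reduction gives the benzylic alcohol, which loses water by acid-catalysed E1 elimination (the C4 cation is stabilised by the ring oxygen and the para C7 oxygen) to give the 2H-chromene.

Step 7
Reactants: 13 2,2-dimethyl-2H-chromen-7-ol
Product: 14 7-hydroxy-2,2-dimethyl-2H-chromene-6-carbaldehyde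
Conditions: MgCl2, Et3N, (CH2O)n, MeCN, reflux
Reagents that add atoms: paraformaldehyde (as formaldehyde), C=O
Why: Casnati–Skattebøl ortho-formylation: the magnesium phenoxide delivers formaldehyde to the ortho position, C6 being preferred over C8 (which is flanked by two oxygens), and a second formaldehyde oxidises the hydroxymethyl stage by hydride transfer.

Step 8
Reactants: 14 7-hydroxy-2,2-dimethyl-2H-chromene-6-carbaldehyde
Product: 15 7-(methoxymethoxy)-2,2-dimethyl-2H-chromene-6-carbaldehyde
Conditions: NaH, DMF, 0 °C; MOMCl, 0 °C → rt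
Reagents that add atoms: chloromethyl methyl ether, COCCl
Why: Williamson-type O-alkylation of the phenoxide protects the hydroxyl next to the aldehyde as the same base-stable acetal used on ring A.

Step 9
Reactants: 8 1-[2-bromo-4-(methoxymethoxy)-3-(3-methylbut-2-en-1-yl)phenyl]ethanone; 15 7-(methoxymethoxy)-2,2-dimethyl-2H-chromene-6-carbaldehyde
Product: 17 rac-1-[2-bromo-4-(methoxymethoxy)-3-(3-methylbut-2-en-1-yl)phenyl]-3-hydroxy-3-[7-(methoxymethoxy)-2,2-dimethyl-2H-chromen-6-yl]propan-1-one, via lithium enolate 16 (not isolated)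
Conditions: LiN(iPr)2, THF, −78 °C; 15, −78 °C; aq. NH4Cl at −78 °C
Reagents that add atoms: none
Why: Lithium enolate aldol addition of the methyl ketone to the non-enolisable aldehyde forms the C2–C3 bond; the carbinol is made racemic on purpose because the next step removes it.

Step 10
Reactants: 17 rac-1-[2-bromo-4-(methoxymethoxy)-3-(3-methylbut-2-en-1-yl)phenyl]-3-hydroxy-3-[7-(methoxymethoxy)-2,2-dimethyl-2H-chromen-6-yl]propan-1-one
Product: 18 1-[2-bromo-4-(methoxymethoxy)-3-(3-methylbut-2-en-1-yl)phenyl]-3-[7-(methoxymethoxy)-2,2-dimethyl-2H-chromen-6-yl]propane-1,3-dione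
Conditions: Dess–Martin periodinane (1.2 equiv), NaHCO3, CH2Cl2, 0 °C → rt
Reagents that add atoms: none
Why: Dess–Martin oxidation of the secondary alcohol gives the 1,3-diketone (largely as its enol) under buffered conditions that leave the alkenes, the bromide and the acetals alone.

Step 11
Reactants: 18 1-[2-bromo-4-(methoxymethoxy)-3-(3-methylbut-2-en-1-yl)phenyl]-3-[7-(methoxymethoxy)-2,2-dimethyl-2H-chromen-6-yl]propane-1,3-dione
Product: 21 (1S,3S)-1-[2-bromo-4-(methoxymethoxy)-3-(3-methylbut-2-en-1-yl)phenyl]-3-[7-(methoxymethoxy)-2,2-dimethyl-2H-chromen-6-yl]propane-1,3-diol, via ring A carbinol ketone 19 (not isolated), via ring B carbinol ketone 20 (not isolated)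
Conditions: RuCl[(S,S)-TsDPEN](p-cymene) (2 mol %), HCO2H/Et3N (5:2), DMF, 40 °C
Reagents that add atoms: none
Why: Noyori asymmetric transfer hydrogenation of a 1,3-diaryl-1,3-diketone: the ruthenium hydride carrying (S,S)-TsDPEN reduces each aryl ketone through the bifunctional six-membered transition state with the aryl group under the cymene ring, which should set (S) at both carbinols and give the anti diol, with most stereochemical error expected to end up in the separable syn diastereomer.

Step 12
Reactants: 21 (1S,3S)-1-[2-bromo-4-(methoxymethoxy)-3-(3-methylbut-2-en-1-yl)phenyl]-3-[7-(methoxymethoxy)-2,2-dimethyl-2H-chromen-6-yl]propane-1,3-diol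
Product: 22 (2S,4S)-7-(methoxymethoxy)-2-[7-(methoxymethoxy)-2,2-dimethyl-2H-chromen-6-yl]-8-(3-methylbut-2-en-1-yl)chroman-4-ol
Conditions: CuI (10 mol %), 3,4,7,8-tetramethyl-1,10-phenanthroline (20 mol %), Cs2CO3 (2 equiv), toluene, 110 °C, argon
Reagents that add atoms: none
Why: Cs2CO3 turns the C2 hydroxyl into its alkoxide, which binds the phenanthroline-ligated monovalent copper centre; this copper alkoxide activates the adjacent C8a–Br bond and C–O reductive elimination forms O1–C8a and releases the catalyst. The closest known reaction type is the Ullmann-type copper-catalysed O-arylation of aliphatic alcohols with aryl halides, which is established in its intramolecular form for chromans and 2-arylchromans. Ring C closes as a six-membered ring by attack of the tethered oxygen on the trigonal carbon C8a with the departing bromide outside the ring (6-exo mode). No stereocentre is created: neither the C2–O nor the C4–O bond is broken, so (2S) follows from the diol with retention and C4 stays (S). The step needs selection between the two hydroxyls and between cyclisation and intermolecular coupling; the C2 oxygen reaches C8a through a six-membered ring whereas the C4 oxygen could only form a four-membered ring, and intramolecularity offsets the hindrance of a bromide flanked by the prenyl group and the side chain. At the diol oxidation level the carbonate base finds no β-hydroxy ketone or flavanone to fragment, dehydrate or ring-open.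

Step 13
Reactants: 22 (2S,4S)-7-(methoxymethoxy)-2-[7-(methoxymethoxy)-2,2-dimethyl-2H-chromen-6-yl]-8-(3-methylbut-2-en-1-yl)chroman-4-ol
Product: 23 (2S)-7-(methoxymethoxy)-2-[7-(methoxymethoxy)-2,2-dimethyl-2H-chromen-6-yl]-8-(3-methylbut-2-en-1-yl)chroman-4-one
Conditions: Dess–Martin periodinane (1.3 equiv), NaHCO3, CH2Cl2, 0 °C → rt
Reagents that add atoms: none
Why: Dess–Martin oxidation of the benzylic C4 alcohol gives the flavanone under near-neutral conditions, so no enolate forms and the O1–C2 bond is not opened.

Step 14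
Reactants: 23 (2S)-7-(methoxymethoxy)-2-[7-(methoxymethoxy)-2,2-dimethyl-2H-chromen-6-yl]-8-(3-methylbut-2-en-1-yl)chroman-4-one
Product: 24 (2S)-7-hydroxy-2-(7-hydroxy-2,2-dimethyl-2H-chromen-6-yl)-8-(3-methylbut-2-en-1-yl)chroman-4-one (CNP0279510.1)
Conditions: 3 M aq. HCl/MeOH (1:10), 40 °C
Reagents that add atoms: none
Why: Acid-catalysed acetal exchange with methanol cleaves both aryl methoxymethyl ethers, and the low temperature and short contact time are chosen to spare the prenyl group, the chromene and the C2 centre.

**Compound list**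

1 | 1-(2-bromo-4-hydroxyphenyl)ethanone | CC(=O)c1ccc(O)cc1Br | starting material
2 | 3-bromo-4-(2-methyl-1,3-dioxolan-2-yl)phenol | CC1(OCCO1)c1ccc(O)cc1Br | intermediate
3 | 2-[2-bromo-4-(methoxymethoxy)phenyl]-2-methyl-1,3-dioxolane | COCOc1ccc(C2(C)OCCO2)c(Br)c1 | intermediate
4 | 1-bromo-3-methylbut-2-ene | CC(C)=CCBr | starting material
5 | [2-bromo-6-(methoxymethoxy)-3-(2-methyl-1,3-dioxolan-2-yl)phenyl]lithium (not isolated) | COCOc1ccc(C2(C)OCCO2)c(Br)c1[Li] | intermediate
6 | [2-bromo-6-(methoxymethoxy)-3-(2-methyl-1,3-dioxolan-2-yl)phenyl]copper (not isolated) | COCOc1ccc(C2(C)OCCO2)c(Br)c1[Cu] | intermediate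
7 | 2-[2-bromo-4-(methoxymethoxy)-3-(3-methylbut-2-en-1-yl)phenyl]-2-methyl-1,3-dioxolane | COCOc1ccc(C2(C)OCCO2)c(Br)c1CC=C(C)C | intermediate
8 | 1-[2-bromo-4-(methoxymethoxy)-3-(3-methylbut-2-en-1-yl)phenyl]ethanone | COCOc1ccc(C(C)=O)c(Br)c1CC=C(C)C | intermediate
9 | resorcinol | Oc1cccc(O)c1 | starting material
10 | 3-methylbut-2-enoic acid | CC(C)=CC(=O)O | starting material
11 | 7-hydroxy-2,2-dimethylchroman-4-one | CC1(C)CC(=O)c2ccc(O)cc2O1 | intermediate
12 | rac-2,2-dimethylchromane-4,7-diol (not isolated) | CC1(C)CC(O)c2ccc(O)cc2O1 | intermediate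
13 | 2,2-dimethyl-2H-chromen-7-ol | CC1(C)C=Cc2ccc(O)cc2O1 | intermediate
14 | 7-hydroxy-2,2-dimethyl-2H-chromene-6-carbaldehyde | CC1(C)C=Cc2cc(C=O)c(O)cc2O1 | intermediate
15 | 7-(methoxymethoxy)-2,2-dimethyl-2H-chromene-6-carbaldehyde | CC1(C)C=Cc2cc(C=O)c(OCOC)cc2O1 | intermediate
16 | lithium 1-[2-bromo-4-(methoxymethoxy)-3-(3-methylbut-2-en-1-yl)phenyl]ethen-1-olate (not isolated) | [Li]OC(=C)c1ccc(OCOC)c(CC=C(C)C)c1Br | intermediate
17 | rac-1-[2-bromo-4-(methoxymethoxy)-3-(3-methylbut-2-en-1-yl)phenyl]-3-hydroxy-3-[7-(methoxymethoxy)-2,2-dimethyl-2H-chromen-6-yl]propan-1-one | CC(C)=CCc1c(OCOC)ccc(C(=O)CC(O)c2cc3c(cc2OCOC)OC(C)(C)C=C3)c1Br | intermediate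
18 | 1-[2-bromo-4-(methoxymethoxy)-3-(3-methylbut-2-en-1-yl)phenyl]-3-[7-(methoxymethoxy)-2,2-dimethyl-2H-chromen-6-yl]propane-1,3-dione | CC(C)=CCc1c(OCOC)ccc(C(=O)CC(=O)c2cc3c(cc2OCOC)OC(C)(C)C=C3)c1Br | intermediate
19 | (3S)-3-[2-bromo-4-(methoxymethoxy)-3-(3-methylbut-2-en-1-yl)phenyl]-3-hydroxy-1-[7-(methoxymethoxy)-2,2-dimethyl-2H-chromen-6-yl]propan-1-one (not isolated) | CC(C)=CCc1c(OCOC)ccc([C@@H](O)CC(=O)c2cc3c(cc2OCOC)OC(C)(C)C=C3)c1Br | intermediate
20 | (3S)-1-[2-bromo-4-(methoxymethoxy)-3-(3-methylbut-2-en-1-yl)phenyl]-3-hydroxy-3-[7-(methoxymethoxy)-2,2-dimethyl-2H-chromen-6-yl]propan-1-one (not isolated) | CC(C)=CCc1c(OCOC)ccc(C(=O)C[C@H](O)c2cc3c(cc2OCOC)OC(C)(C)C=C3)c1Br | intermediate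
21 | (1S,3S)-1-[2-bromo-4-(methoxymethoxy)-3-(3-methylbut-2-en-1-yl)phenyl]-3-[7-(methoxymethoxy)-2,2-dimethyl-2H-chromen-6-yl]propane-1,3-diol | CC(C)=CCc1c(OCOC)ccc([C@@H](O)C[C@H](O)c2cc3c(cc2OCOC)OC(C)(C)C=C3)c1Br | intermediate
22 | (2S,4S)-7-(methoxymethoxy)-2-[7-(methoxymethoxy)-2,2-dimethyl-2H-chromen-6-yl]-8-(3-methylbut-2-en-1-yl)chroman-4-ol | CC(C)=CCc1c(OCOC)ccc2c1O[C@H](c1cc3c(cc1OCOC)OC(C)(C)C=C3)C[C@@H]2O | intermediate
23 | (2S)-7-(methoxymethoxy)-2-[7-(methoxymethoxy)-2,2-dimethyl-2H-chromen-6-yl]-8-(3-methylbut-2-en-1-yl)chroman-4-one | CC(C)=CCc1c(OCOC)ccc2c1O[C@H](c1cc3c(cc1OCOC)OC(C)(C)C=C3)CC2=O | intermediate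
24 | (2S)-7-hydroxy-2-(7-hydroxy-2,2-dimethyl-2H-chromen-6-yl)-8-(3-methylbut-2-en-1-yl)chroman-4-one | CC(C)=CCc1c(O)ccc2c1O[C@H](c1cc3c(cc1O)OC(C)(C)C=C3)CC2=O | target

**Count and risks**

Total step count: 14. Longest linear sequence: 10 steps (steps 1–4 or 5–8, then 9–14).

Steps most likely to fail:

1. Step 12. The C8a–Br bond carries a substituent on each neighbouring carbon, so its activation by monovalent copper may be too slow; the catalyst could then decay before ring closure and the bromide be lost by reduction. Fallback, from 21 back to 22: the same O1–C8a bond would be closed on palladium with Pd(OAc)2, 2-(di-tert-butylphosphino)-1,1'-binaphthyl and Cs2CO3 in toluene at 80 °C. Zerovalent palladium inserts readily into hindered aryl bromides, and the bulky phosphine favours C–O reductive elimination over β-hydride loss from the benzylic alkoxide. This changes the metal and the elementary steps and makes no compound outside the list (F0).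

2. Step 11. Hydride transfer to the chelated enol of a diketone with two ortho-substituted aryl groups may be sluggish or incomplete, the anti selectivity may erode, or the mono-reduced stage may dehydrate. Fallback, from 8 and 15 back to 21, leaving out 17 and 18: enolboration of 8 with Ipc2BCl/Et3N (the antipode that delivers the (S)-carbinol) and addition to 15 at −78 °C would give hydroxy ketone 20 as an isolated compound. Me4NBH(OAc)3 in MeCN/AcOH at −30 °C would then reduce the ring A carbonyl anti to the C2 hydroxyl by internal hydride delivery (Evans–Saksena reduction). The C2 configuration would then rest on the boron reagent alone; no compound outside the list is made (F0).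

3. Step 14. Protic acid may cyclise the prenyl group onto the freed C7 phenol, add to the electron-rich chromene, or reversibly open the O1–C2 bond and erode the C2 configuration. Fallback, from 23 back to 24: Et3SiOTf with 2,2'-bipyridyl in CH2Cl2 at 0 °C should exchange both methoxymethyl ethers directly for triethylsilyl ethers without a Brønsted acid, giving (2S)-7-(triethylsilyloxy)-2-[2,2-dimethyl-7-(triethylsilyloxy)-2H-chromen-6-yl]-8-(3-methylbut-2-en-1-yl)chroman-4-one F1. Buffered fluoride (Bu4NF/AcOH, THF, 0 °C) would then release the two phenols.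

**Further compounds**

F0 | step 12 | none | none
F0 | step 11 | none | none
F1 | step 14 | (2S)-7-(triethylsilyloxy)-2-[2,2-dimethyl-7-(triethylsilyloxy)-2H-chromen-6-yl]-8-(3-methylbut-2-en-1-yl)chroman-4-one | CC(C)=CCc1c(O[Si](CC)(CC)CC)ccc2c1O[C@H](c1cc3c(cc1O[Si](CC)(CC)CC)OC(C)(C)C=C3)CC2=O
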